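The benzo ring carries bromine at C4 and at C7. These lie 1,4 to each other across the ring, on either side of the C3a–C7a fusion bond. A didehydroarene formed from an enediyne whose alkene is the pyrrole C2=C3 bond has its unpaired electrons on these two carbons. The route therefore disconnects C5–C6 together with both aryl C–Br bonds. One thermal operation, a Bergman cycloaromatization run in a bromine-atom donor, should close the six-membered ring and install both bromines. The precursor is a 2,3-diethynylpyrrole with an N-benzenesulfonyl group, chosen because it has no weak C–H bond. Three steps lead to it from a bromopyrrole aldehyde. Desulfonylation, C3 chlorination and C2 bromination complete the target.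

Key step: step 4

Remark: the target, 2,4,7-tribromo-3-chloro-1H-indole, is planar and has no stereogenic element, so there is no enantiomer to select and no step controls configuration; 3-bromo-1H-pyrrole-2-carbaldehyde (1) is taken as a catalogue compound.

Step 1
Reactants: 1 3-bromo-1H-pyrrole-2-carbaldehyde; 2 benzenesulfonyl chloride
Product: 3 3-bromo-1-(phenylsulfonyl)-1H-pyrrole-2-carbaldehyde
Conditions: NaH (1.1 equiv), THF, 0 °C to rt
Reagents that add atoms: benzenesulfonyl chloride, O=S(=O)(Cl)c1ccccc1
Why: N-sulfonylation of the pyrrolide anion, whose N–H is acidified by the 2-formyl group, should be clean, and the electron-withdrawing group activates C3–Br for palladium, restores the electrophilicity of the aldehyde and later shields the heterocycle from radicals.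

Step 2
Reactants: 3 3-bromo-1-(phenylsulfonyl)-1H-pyrrole-2-carbaldehyde; 4 trimethylsilylacetylene
Product: 5 1-(phenylsulfonyl)-3-[(trimethylsilyl)ethynyl]-1H-pyrrole-2-carbaldehyde
Conditions: PdCl2(PPh3)2 (cat.), CuI (cat.), Et3N, THF, 55 °C, argon
Reagents that add atoms: trimethylsilylacetylene, C#C[Si](C)(C)C
Why: Sonogashira coupling should proceed because the C3–Br bond lies ortho to a formyl group on an electron-poor N-sulfonylpyrrole and adds readily to Pd(0), while the tertiary amine leaves the aldehyde and the N–S bond untouched.

Step 3
Reactants: 5 1-(phenylsulfonyl)-3-[(trimethylsilyl)ethynyl]-1H-pyrrole-2-carbaldehyde; 6 dimethyl (1-diazo-2-oxopropyl)phosphonate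
Product: 8 2,3-diethynyl-1-(phenylsulfonyl)-1H-pyrrole, via desilylated aldehyde 7 (not isolated)
Conditions: K2CO3, MeOH/THF, 0 °C to rt, short reaction time
Reagents that add atoms: dimethyl (1-diazo-2-oxopropyl)phosphonate, CC(=O)C(=[N+]=[N-])P(=O)(OC)OC
Why: In the Ohira–Bestmann form of the Seyferth–Gilbert homologation the diazomethylphosphonate anion released from 6 turns the aldehyde into the terminal alkyne through a diazoalkene and a 1,2-hydrogen shift, and the same carbonate/methanol medium removes the C-silyl group, so both free alkynes come from one operation.

Step 4
Reactants: 8 2,3-diethynyl-1-(phenylsulfonyl)-1H-pyrrole; 9 bromotrichloromethane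
Product: 11 4,7-dibromo-1-(phenylsulfonyl)-1H-indole, via 4,7-didehydroindole diradical 10 (not isolated)
Conditions: neat 9 as solvent and bromine donor (8 at 1–2 mM), freeze–pump–thaw degassed, sealed heavy-walled glass tube, dark, preheated block, 200 °C; 9 recovered by distillation
Reagents that add atoms: bromotrichloromethane, BrC(Cl)(Cl)Cl
Why: Proposed new method: the pyrrole C2=C3 bond and its two ethynyl groups make up a (Z)-hex-3-ene-1,5-diyne, so heating should couple the two terminal alkyne carbons through their in-plane π orbitals (Bergman cycloaromatization) to the σ,σ-diradical 10 with its spins at C4 and C7, each of which then takes a bromine atom from the weak C–Br bond of 9 while the two trichloromethyl radicals pair to hexachloroethane. The closest known reaction type is the thermal Bergman cyclization of arene- and heteroarene-fused enediynes with capture of the 1,4-didehydroarene by a tetrahalomethane to give a 1,4-dihaloarene, whereas double bromine capture on a pyrrole-fused enediyne has not been shown. The one new ring, the six-membered benzo ring, closes by C1–C6 (endo,endo-dig) bond formation at the future C5–C6, and no stereocentre arises. Regiochemistry needs no control because the enediyne topology puts the radical sites next to C3a and C7a; the selectivity that matters is bromine capture against hydrogen capture, ring reopening and attack of the C7 radical on the sulfonyl arene, and it is secured by using the donor as solvent (about 10 M) and a substrate without any weak C–H bond, which is why benzenesulfonyl is used and not tosyl with its benzylic CH3. Chain addition of trichloromethyl radicals to the terminal alkynes depends on the concentration of substrate and of radicals, so it is held back by millimolar dilution, exclusion of oxygen and light, and fast heating to a temperature at which the unimolecular closure dominates. Donor 9 is preferred to carbon tetrabromide because neither 9 nor its spent form C2Cl6 liberates Br2 at 200 °C, as CBr4 and C2Br6 do, and the bulky N-sulfonyl group pushes the C2 alkyne toward its partner, which offsets part of the wider terminus distance on a five-membered ring.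

Step 5
Reactants: 11 4,7-dibromo-1-(phenylsulfonyl)-1H-indole
Product: 12 4,7-dibromo-1H-indole
Conditions: aq NaOH, THF/MeOH, 50 °C
Reagents that add atoms: none
Why: Hydrolytic cleavage of an N-sulfonylindole (hydroxide attacks sulfur, indolide leaves) is eased by peri strain with the C7 bromine and does not touch aryl bromides.

Step 6
Reactants: 12 4,7-dibromo-1H-indole; 13 N-chlorosuccinimide
Product: 14 4,7-dibromo-3-chloro-1H-indole
Conditions: NCS (1.0 equiv), DMF, 0 °C to rt, dark
Reagents that add atoms: N-chlorosuccinimide, O=C1CCC(=O)N1Cl
Why: Electrophilic aromatic substitution should occur at C3, the enamine-like and most nucleophilic carbon of an N–H indole, while the benzo ring is deactivated by its two bromines and one equivalent of reagent limits the reaction to monochlorination.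

Step 7
Reactants: 14 4,7-dibromo-3-chloro-1H-indole; 15 N-bromosuccinimide
Product: 16 2,4,7-tribromo-3-chloro-1H-indole
Conditions: NBS (1.0 equiv), anhydrous CH2Cl2, 0 °C to rt, dark; rapid chromatography, cold dark storage
Reagents that add atoms: N-bromosuccinimide, O=C1CCC(=O)N1Br
Why: Electrophilic bromination of a 3-haloindole should place bromine at C2, the only open position of the pyrrole ring, either directly or after ipso attack at C3 and 1,2-shift of the more mobile bromine, and dry conditions prevent diversion to oxindole-type oxidation.

Compound list
1 | 3-bromo-1H-pyrrole-2-carbaldehyde | O=Cc1[nH]ccc1Br | starting material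
2 | benzenesulfonyl chloride | O=S(=O)(Cl)c1ccccc1 | starting material
3 | 3-bromo-1-(phenylsulfonyl)-1H-pyrrole-2-carbaldehyde | O=Cc1c(Br)ccn1S(=O)(=O)c1ccccc1 | intermediate
4 | trimethylsilylacetylene | C#C[Si](C)(C)C | starting material
5 | 1-(phenylsulfonyl)-3-[(trimethylsilyl)ethynyl]-1H-pyrrole-2-carbaldehyde | O=Cc1c(C#C[Si](C)(C)C)ccn1S(=O)(=O)c1ccccc1 | intermediate
6 | dimethyl (1-diazo-2-oxopropyl)phosphonate | CC(=O)C(=[N+]=[N-])P(=O)(OC)OC | starting material
7 | 3-ethynyl-1-(phenylsulfonyl)-1H-pyrrole-2-carbaldehyde (not isolated) | O=Cc1c(C#C)ccn1S(=O)(=O)c1ccccc1 | intermediate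
8 | 2,3-diethynyl-1-(phenylsulfonyl)-1H-pyrrole | C#Cc1ccn(S(=O)(=O)c2ccccc2)c1C#C | intermediate
9 | bromotrichloromethane | BrC(Cl)(Cl)Cl | starting material
10 | 1-(phenylsulfonyl)-4,7-didehydro-1H-indole, σ,σ-diradical at C4 and C7 (not isolated) | O=S(=O)(c1ccccc1)n1ccc2[c]cc[c]c12 | intermediate
11 | 4,7-dibromo-1-(phenylsulfonyl)-1H-indole | O=S(=O)(c1ccccc1)n1ccc2c(Br)ccc(Br)c12 | intermediate
12 | 4,7-dibromo-1H-indole | Brc1ccc(Br)c2[nH]ccc12 | intermediate
13 | N-chlorosuccinimide | O=C1CCC(=O)N1Cl | starting material
14 | 4,7-dibromo-3-chloro-1H-indole | Clc1c[nH]c2c(Br)ccc(Br)c12 | intermediate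
15 | N-bromosuccinimide | O=C1CCC(=O)N1Br | starting material
16 | 2,4,7-tribromo-3-chloro-1H-indole (achiral) | Clc1c(Br)[nH]c2c(Br)ccc(Br)c12 | target

Total step count: 7. Longest linear sequence: 7 (1 to 16).

Steps most likely to fail

1. Step 4 (Proposed new method).
- What may go wrong: chain addition of trichloromethyl radicals across the terminal alkynes, followed by oligomerisation, may consume the enediyne faster than it cyclises. The diradical may also reopen before it is trapped, or the C7 radical may attack the sulfonyl arene.
- Fallback (known chemistry, opposite ring construction): the pyrrole ring is built onto a benzene that already carries both bromines. None of compounds 1–11 can be carried over, so the fallback sets out from commercial 1,4-dibromo-2-nitrobenzene F1 in place of 8. Treatment with three equivalents of vinylmagnesium bromide F2 in THF at −40 °C is a Bartoli indole synthesis, for which the bromine ortho to the nitro group is the required steering substituent. It should give 4,7-dibromo-1H-indole directly. The route is rejoined at 12, and steps 6 and 7 follow unchanged.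

2. Step 3.
- What may go wrong: methoxide may cleave the N–S bond while the 2-formyl group still makes the pyrrolide a good leaving group. That would expose an N–H aldehyde that homologates sluggishly and an unprotected diyne that does not keep.
- Fallback: it sets out from 5 and avoids methoxide as long as the aldehyde is present. (Trimethylsilyl)diazomethane F3 is deprotonated with LDA in THF at −78 °C to lithio(trimethylsilyl)diazomethane F4. This adds to the aldehyde of 5 and, after Peterson-type loss of silanolate and loss of nitrogen, rearranges (Colvin rearrangement) to 2-ethynyl-1-(phenylsulfonyl)-3-[(trimethylsilyl)ethynyl]-1H-pyrrole F5. The remaining C-silyl group is then removed with acetic-acid-buffered TBAF in THF at 0 °C, which returns the material to the route at 8.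

3. Step 7.
- What may go wrong: ipso attack at C3 followed by migration or exchange of chlorine instead of bromine may scramble the two halogens. The doubly deactivated ring may also react so slowly that oxidation and decomposition of the sensitive dihaloindole take over.
- Fallback: it sets out from 11 and fixes the C2 bromine by deprotonation instead of electrophilic substitution. LDA in THF at −78 °C removes the C2 proton, which the neighbouring sulfonyl group makes the most acidic (directed lithiation), to give 4,7-dibromo-2-lithio-1-(phenylsulfonyl)indole F6. This is quenched with 1,2-dibromo-1,1,2,2-tetrachloroethane F7 to give 2,4,7-tribromo-1-(phenylsulfonyl)-1H-indole F8. Hydrolysis with aqueous NaOH in THF/MeOH gives 2,4,7-tribromo-1H-indole F9, whose only free nucleophilic position is C3. Chlorination with 13 in DMF should then deliver the target without regiochemical ambiguity, and the fallback meets the route at 16.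

Further compounds
F1 | step 4 | 1,4-dibromo-2-nitrobenzene | O=[N+]([O-])c1cc(Br)ccc1Br
F2 | step 4 | vinylmagnesium bromide | C=C[Mg]Br
F3 | step 3 | (trimethylsilyl)diazomethane | C[Si](C)(C)C=[N+]=[N-]
F4 | step 3 | lithio(trimethylsilyl)diazomethane | [Li]C(=[N+]=[N-])[Si](C)(C)C
F5 | step 3 | 2-ethynyl-1-(phenylsulfonyl)-3-[(trimethylsilyl)ethynyl]-1H-pyrrole | C#Cc1c(C#C[Si](C)(C)C)ccn1S(=O)(=O)c1ccccc1
F6 | step 7 | 4,7-dibromo-2-lithio-1-(phenylsulfonyl)indole | [Li]c1cc2c(Br)ccc(Br)c2n1S(=O)(=O)c1ccccc1
F7 | step 7 | 1,2-dibromo-1,1,2,2-tetrachloroethane | ClC(Cl)(Br)C(Cl)(Cl)Br
F8 | step 7 | 2,4,7-tribromo-1-(phenylsulfonyl)-1H-indole | Brc1cc2c(Br)ccc(Br)c2n1S(=O)(=O)c1ccccc1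
F9 | step 7 | 2,4,7-tribromo-1H-indole | Brc1cc2c(Br)ccc(Br)c2[nH]1
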